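**Strategy.** Ring B is dissected into two three-carbon units: C9–C10–C5, held as a non-enolisable 1,3-diketone (ring A ketone at C5, side-chain ketone at C9, quaternary C10 between them), and C6–C7–C8, an α-silyloxy ethyl ketone that is nucleophilic at both α-carbons. A single titanium-mediated double aldol condensation joins C8 to C9, creating the tetrasubstituted C8=C9 alkene, and C6 to C5, so that ring B emerges as a 6-hydroxy-5,8-dien-7-one with both oxygens in place. C10 stems from an asymmetric decarboxylative allylation; C5, C6 and C7 are then set by substrate-controlled reductions.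

Key step: step 8

Remark: labdane numbering (C1–C20) is used for the target and the bicyclic intermediates, β is the face of the C10 methyl group, and the sense of induction in step 2 is assumed to follow the parent 2-methylcyclohexanone case.

Step 1
Reactants: 1 2,2,6-trimethylcyclohexan-1-one; 2 allyl chloroformate
Product: 3 allyl 2,6,6-trimethylcyclohex-1-en-1-yl carbonate
Conditions: LiN(SiMe3)2, THF, 0 °C; then 2, −78 → 23 °C
Reagents that add atoms: none
Why: The ketone can enolise on one side only and the hard chloroformate should acylate the enolate on oxygen (enol carbonate formation).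

Step 2
Reactants: 3 allyl 2,6,6-trimethylcyclohex-1-en-1-yl carbonate
Product: 4 (2R)-2-allyl-2,6,6-trimethylcyclohexan-1-one
Conditions: Pd2(dba)3 (2.5 mol %), (R)-t-BuPHOX (6 mol %), THF, 25 °C
Reagents that add atoms: none
Why: Decarboxylative asymmetric Tsuji allylation; the chiral phosphinooxazoline ligand controls the face of C–C bond formation at the tetrasubstituted enolate carbon and sets the quaternary C10 (the (S)-ligand is known to favour the (S)-ketone in this reaction class, so the (R)-ligand is used).

Step 3
Reactants: 4 (2R)-2-allyl-2,6,6-trimethylcyclohexan-1-one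
Product: 5 (2R)-2-(1-hydroxyprop-2-en-1-yl)-2,6,6-trimethylcyclohexan-1-one (both carbinol epimers)
Conditions: SeO2 (0.5 equiv), t-BuOOH, CH2Cl2, 23 °C
Reagents that add atoms: selenium dioxide O=[Se]=O; tert-butyl hydroperoxide CC(C)(C)OO
Why: SeO2 allylic oxidation (ene reaction, then [2,3]-sigmatropic shift) should oxidise the only allylic CH2 (future C9) and leave the alkene terminal; the ketone has no α-hydrogen and the carbinol configuration is erased in step 6.

Step 4
Reactants: 6 methyl acetoacetate
Product: 7 methyl (2E)-3-[(trifluoromethanesulfonyl)oxy]but-2-enoate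
Conditions: Tf2O, aq. Me4NOH, hexanes, 5 → 23 °C
Reagents that add atoms: trifluoromethanesulfonic anhydride O=S(=O)(OS(=O)(=O)C(F)(F)F)C(F)(F)F
Why: Enol triflate formation; the non-chelated tetramethylammonium enolate should be triflated with the triflate trans to the ester (E), which fixes the later C13=C14 geometry.

Step 5
Reactants: 5 (2R)-2-(1-hydroxyprop-2-en-1-yl)-2,6,6-trimethylcyclohexan-1-one; 7 methyl (2E)-3-[(trifluoromethanesulfonyl)oxy]but-2-enoate
Product: 9 methyl (2E)-6-hydroxy-3-methyl-6-[(1R)-1,3,3-trimethyl-2-oxocyclohexyl]hex-2-enoate (carbinol epimers), via B-alkyl-9-BBN adduct 8 (not isolated)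
Conditions: 9-BBN, THF, 23 °C; then 7, Pd(dppf)Cl2, AsPh3, Cs2CO3, DMF/H2O, 23 °C
Reagents that add atoms: none
Why: Anti-Markovnikov hydroboration of the terminal alkene followed by B-alkyl Suzuki–Miyaura coupling, which proceeds with retention of the triflate geometry; the congested ring ketone should not be reduced and the mild base at 23 °C limits retro-aldol cleavage.

Step 6
Reactants: 9 methyl (2E)-6-hydroxy-3-methyl-6-[(1R)-1,3,3-trimethyl-2-oxocyclohexyl]hex-2-enoate
Product: 10 methyl (2E)-3-methyl-6-oxo-6-[(1R)-1,3,3-trimethyl-2-oxocyclohexyl]hex-2-enoate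
Conditions: Dess–Martin periodinane, CH2Cl2, 23 °C
Reagents that add atoms: none
Why: Neutral oxidation of the secondary alcohol gives the 1,3-diketone, which cannot enolise between the carbonyl groups and so keeps C10 intact.

Step 7
Reactants: 11 1-hydroxybutan-2-one
Product: 12 1-[(tert-butyldimethylsilyl)oxy]butan-2-one
Conditions: t-BuMe2SiCl, imidazole, DMF, 23 °C
Reagents that add atoms: tert-butyldimethylsilyl chloride CC(C)(C)[Si](C)(C)Cl
Why: Standard silylation of the primary alcohol; the bulky, poorly chelating silyl ether later steers the first enolisation to the ethyl side.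

Step 8
Reactants: 10 methyl (2E)-3-methyl-6-oxo-6-[(1R)-1,3,3-trimethyl-2-oxocyclohexyl]hex-2-enoate; 12 1-[(tert-butyldimethylsilyl)oxy]butan-2-one
Product: 15 methyl (10R,13E)-6-hydroxy-7-oxolabda-5,8,13-trien-15-oate, via mono-aldol adduct 13 (not isolated), via bis-aldol adduct 14 (not isolated)
Conditions: TiCl4, Bu3N, CH2Cl2, −78 → 23 °C; then 2 M HCl, THF, 23 °C
Reagents that add atoms: none
Why: The kinetically formed titanium enolate of 12 (enolisation on the ethyl side, away from the bulky, non-chelating silyloxy group) should add through C8 to the C9 carbonyl of the TiCl4-chelated diketone 10, the less hindered of its two ketones, to give 13; renewed enolisation, now possible only at C6, is followed by intramolecular aldol addition to the C5 ketone (14), and β-elimination of both tertiary aldolates with acidic cleavage of the silyl enol ether gives the cross-conjugated diosphenol 15. The closest known reaction types are the titanium-mediated crossed aldol addition between two ketones, the TiCl4-mediated [3+3] cyclocondensation of 1,3-dinucleophiles with 2,2-disubstituted 1,3-diketones and the aldol closure of a Robinson annulation. Ring B closes in the 6-(enolendo)-exo-trig mode. No stereocentre is created in 15 (C5, C6, C8 and C9 end up sp2) and the quaternary C10 cannot epimerise. The step needs regioselectivity (C8 to C9, C6 to C5), secured by the different steric demand of the two carbonyl groups of 10 and by the order of enolisation of 12, and it needs suppression of retro-Claisen cleavage of 10, secured by the Lewis acidic, non-nucleophilic medium.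

Step 9
Reactants: 15 methyl (10R,13E)-6-hydroxy-7-oxolabda-5,8,13-trien-15-oate
Product: 16 methyl (5S,6S,10S,13E)-6,7-dihydroxylabda-8,13-dien-15-oate (C7 epimers)
Conditions: NaBH4, CeCl3·7H2O, MeOH, −20 → 0 °C
Reagents that add atoms: none
Why: Luche-type borohydride reduction through the 6,7-diketone tautomer, in which C5 is epimerisable and should settle as the trans ring fusion (5α-H); hydride should attack C6 from the α face, opposite the axial methyl groups on C4 and C10, giving the 6β-alcohol, while C7 forms without control and is corrected in steps 10 and 11.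

Step 10
Reactants: 16 methyl (5S,6S,10S,13E)-6,7-dihydroxylabda-8,13-dien-15-oate
Product: 17 methyl (5S,6S,10S,13E)-6-hydroxy-7-oxolabda-8,13-dien-15-oate
Conditions: MnO2, CH2Cl2, 23 °C
Reagents that add atoms: none
Why: MnO2 oxidises allylic alcohols selectively, so both C7 epimers should converge on one enone while the hindered, non-allylic 6β-hydroxyl is left.

Step 11
Reactants: 17 methyl (5S,6S,10S,13E)-6-hydroxy-7-oxolabda-8,13-dien-15-oate
Product: 18 methyl (5S,6S,7S,10S,13E)-6,7-dihydroxylabda-8,13-dien-15-oate
Conditions: Me4NBH(OAc)3, AcOH/MeCN, −30 °C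
Reagents that add atoms: none
Why: Evans–Saksena hydroxyl-directed reduction; the 6β-hydroxyl exchanges onto boron and delivers hydride intramolecularly to the β face of C7, which should give the 7α-alcohol trans to the 6β-hydroxyl.

Step 12
Reactants: 18 methyl (5S,6S,7S,10S,13E)-6,7-dihydroxylabda-8,13-dien-15-oate
Product: 19 (5S,6S,7S,10S,13E)-6,7-dihydroxylabda-8,13-dien-15-oic acid
Conditions: LiOH, THF/MeOH/H2O, 40 °C; then 1 M HCl, 0 °C
Reagents that add atoms: lithium hydroxide [Li+].[OH-]
Why: Saponification of the methyl ester is done before the two secondary esters are installed, because it could not be done selectively afterwards.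

Step 13
Reactants: 19 (5S,6S,7S,10S,13E)-6,7-dihydroxylabda-8,13-dien-15-oic acid; 20 3-methylbutanoyl chloride
Product: 22 (5S,6S,7S,10S,13E)-6-hydroxy-7-(3-methylbutanoyloxy)labda-8,13-dien-15-oic acid, via mixed isovaleric anhydride 21 (not isolated)
Conditions: pyridine, DMAP (cat.), CH2Cl2, −20 → 0 °C; then H2O, THF
Reagents that add atoms: water O
Why: Acylation should take place at the accessible allylic 7α-hydroxyl and not at the 6β-hydroxyl, which is 1,3-diaxial to the methyl groups on C4 and C10; the carboxyl group is acylated in passing and freed again by the aqueous quench.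

Step 14
Reactants: 22 (5S,6S,7S,10S,13E)-6-hydroxy-7-(3-methylbutanoyloxy)labda-8,13-dien-15-oic acid; 23 acetic anhydride
Product: 25 (5S,6S,7S,10S,13E)-6-acetoxy-7-(3-methylbutanoyloxy)labda-8,13-dien-15-oic acid, via mixed acetic anhydride 24 (not isolated)
Conditions: Et3N, DMAP, CH2Cl2, 40 °C; then aq. NaHCO3, THF; 1 M HCl, 0 °C
Reagents that add atoms: water O
Why: DMAP-catalysed acetylation under forcing conditions should esterify the hindered 6β-hydroxyl; the trans-diaxial arrangement of the two esters prevents acyl migration and the aqueous quench restores the acid.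

**Compound list**

1 | 2,2,6-trimethylcyclohexan-1-one | CC1CCCC(C)(C)C1=O | starting material
2 | allyl chloroformate | C=CCOC(=O)Cl | starting material
3 | allyl 2,6,6-trimethylcyclohex-1-en-1-yl carbonate | C=CCOC(=O)OC1=C(C)CCCC1(C)C | intermediate
4 | (2R)-2-allyl-2,6,6-trimethylcyclohexan-1-one | C=CC[C@@]1(C)CCCC(C)(C)C1=O | intermediate
5 | (2R)-2-(1-hydroxyprop-2-en-1-yl)-2,6,6-trimethylcyclohexan-1-one, both carbinol epimers | C=CC(O)[C@@]1(C)CCCC(C)(C)C1=O | intermediate
6 | methyl acetoacetate | COC(=O)CC(C)=O | starting material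
7 | methyl (2E)-3-[(trifluoromethanesulfonyl)oxy]but-2-enoate | COC(=O)/C=C(\C)OS(=O)(=O)C(F)(F)F | intermediate
8 | (2R)-2-[3-(9-borabicyclo[3.3.1]nonan-9-yl)-1-hydroxypropyl]-2,6,6-trimethylcyclohexan-1-one (B-alkyl-9-BBN adduct, not isolated) | OC(CCB1C2CCCC1CCC2)[C@@]3(C)CCCC(C)(C)C3=O | intermediate
9 | methyl (2E)-6-hydroxy-3-methyl-6-[(1R)-1,3,3-trimethyl-2-oxocyclohexyl]hex-2-enoate, carbinol epimers | COC(=O)/C=C(\C)CCC(O)[C@@]1(C)CCCC(C)(C)C1=O | intermediate
10 | methyl (2E)-3-methyl-6-oxo-6-[(1R)-1,3,3-trimethyl-2-oxocyclohexyl]hex-2-enoate | COC(=O)/C=C(\C)CCC(=O)[C@@]1(C)CCCC(C)(C)C1=O | intermediate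
11 | 1-hydroxybutan-2-one | CCC(=O)CO | starting material
12 | 1-[(tert-butyldimethylsilyl)oxy]butan-2-one | CCC(=O)CO[Si](C)(C)C(C)(C)C | intermediate
13 | mono-aldol adduct: 10 with C9 as a tertiary carbinol bearing the 4-silyloxy-3-oxobutan-2-yl group (present as titanium aldolate, diastereomers, not isolated) | COC(=O)/C=C(\C)CCC(O)(C(C)C(=O)CO[Si](C)(C)C(C)(C)C)[C@@]1(C)CCCC(C)(C)C1=O | intermediate
14 | bis-aldol adduct: methyl (13E)-6-[(tert-butyldimethylsilyl)oxy]-5,9-dihydroxy-7-oxolabd-13-en-15-oate (titanium aldolate, diastereomers, not isolated) | O=C1C(O[Si](C)(C)C(C)(C)C)C2(O)C(C)(C)CCC[C@]2(C)C(O)(CC/C(C)=C/C(=O)OC)C1C | intermediate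
15 | methyl (10R,13E)-6-hydroxy-7-oxolabda-5,8,13-trien-15-oate (diosphenol) | O=C1C(O)=C2C(C)(C)CCC[C@]2(C)C(CC/C(C)=C/C(=O)OC)=C1C | intermediate
16 | methyl (5S,6S,10S,13E)-6,7-dihydroxylabda-8,13-dien-15-oate, C7 epimers | O[C@@H]1C(O)C(C)=C(CC/C(C)=C/C(=O)OC)[C@@]2(C)CCCC(C)(C)[C@H]12 | intermediate
17 | methyl (5S,6S,10S,13E)-6-hydroxy-7-oxolabda-8,13-dien-15-oate | O[C@@H]1C(=O)C(C)=C(CC/C(C)=C/C(=O)OC)[C@@]2(C)CCCC(C)(C)[C@H]12 | intermediate
18 | methyl (5S,6S,7S,10S,13E)-6,7-dihydroxylabda-8,13-dien-15-oate (6β,7α-diol) | O[C@@H]1[C@@H](O)C(C)=C(CC/C(C)=C/C(=O)OC)[C@@]2(C)CCCC(C)(C)[C@H]12 | intermediate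
19 | (5S,6S,7S,10S,13E)-6,7-dihydroxylabda-8,13-dien-15-oic acid | O[C@@H]1[C@@H](O)C(C)=C(CC/C(C)=C/C(=O)O)[C@@]2(C)CCCC(C)(C)[C@H]12 | intermediate
20 | 3-methylbutanoyl chloride (isovaleryl chloride) | CC(C)CC(=O)Cl | starting material
21 | mixed anhydride of 22 with 3-methylbutanoic acid (not isolated) | O[C@@H]1[C@@H](OC(=O)CC(C)C)C(C)=C(CC/C(C)=C/C(=O)OC(=O)CC(C)C)[C@@]2(C)CCCC(C)(C)[C@H]12 | intermediate
22 | (5S,6S,7S,10S,13E)-6-hydroxy-7-(3-methylbutanoyloxy)labda-8,13-dien-15-oic acid | O[C@@H]1[C@@H](OC(=O)CC(C)C)C(C)=C(CC/C(C)=C/C(=O)O)[C@@]2(C)CCCC(C)(C)[C@H]12 | intermediate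
23 | acetic anhydride | CC(=O)OC(C)=O | starting material
24 | mixed anhydride of 25 with acetic acid (not isolated) | CC(=O)O[C@@H]1[C@@H](OC(=O)CC(C)C)C(C)=C(CC/C(C)=C/C(=O)OC(C)=O)[C@@]2(C)CCCC(C)(C)[C@H]12 | intermediate
25 | (5S,6S,7S,10S,13E)-6-acetoxy-7-(3-methylbutanoyloxy)labda-8,13-dien-15-oic acid | CC(=O)O[C@@H]1[C@@H](OC(=O)CC(C)C)C(C)=C(CC/C(C)=C/C(=O)O)[C@@]2(C)CCCC(C)(C)[C@H]12 | target

**Step count.** Total: 14 steps. Longest linear sequence: 12 steps (1, 2, 3, 5, 6, 8, 9, 10, 11, 12, 13, 14).

**Steps most likely to fail**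

Step 8. The C9 aldolate may fragment across the C9–C10 bond (retro-Claisen-type loss of the acyl group), 12 may enolise first on the silyloxy side, or the second aldol addition may stall at the congested C5 carbonyl. The fallback sets out from 10 and 12 and comes back at 15, with the two C–C bonds made in separate operations. Ketone 12 is converted with LiN(iPr)2 and Me3SiCl (THF, −78 °C) into the trimethylsilyl enol ether F1. Mukaiyama aldol addition of F1 to 10 (TiCl4, CH2Cl2, −78 °C) should give the mono-aldol 13, which is now isolated. Dehydration of 13 with Burgess reagent should give the enone F2. NaOMe in MeOH at 60 °C then equilibrates the alkene isomers through the dienolate, closes ring B by a Robinson-type aldol condensation onto the C5 ketone and removes the silyl group, giving 15.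

Step 9. Hydride delivery to the diosphenol may show poor facial selectivity at C6, protonation at C5 may give some cis ring fusion, or the enone may be over-reduced. The fallback sets out from 15 and comes back at 17, bypassing 16 and step 10, and makes no new compound. Zn dust in AcOH at 23 °C should reduce the diketone tautomer by electron transfer to the enediol, which should ketonise to the conjugated 7-ketone with protonation of C6 from the less hindered α face.

Step 3. The allylic oxidation next to the quaternary centre may be slow or may run on to the enone. The fallback sets out from 4 and comes back at 5. Isomerisation of the allyl group with RuHCl(CO)(PPh3)3 (PhMe, 80 °C) should give the propenyl ketone F3. Ozonolysis (O3, CH2Cl2, −78 °C; Me2S) should give the keto aldehyde F4. Vinylmagnesium bromide (THF, −78 °C) should add to the aldehyde and not to the hindered ketone, giving 5.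

**Further compounds**

F1 | step 8 | (2Z)-1-[(tert-butyldimethylsilyl)oxy]-2-[(trimethylsilyl)oxy]but-2-ene | C/C=C(\O[Si](C)(C)C)CO[Si](C)(C)C(C)(C)C
F2 | step 8 | methyl (2E)-6-{4-[(tert-butyldimethylsilyl)oxy]-3-oxobutan-2-ylidene}-3-methyl-6-[(1R)-1,3,3-trimethyl-2-oxocyclohexyl]hex-2-enoate, alkene isomers at the new double bond | COC(=O)/C=C(\C)CCC(=C(C)C(=O)CO[Si](C)(C)C(C)(C)C)[C@@]1(C)CCCC(C)(C)C1=O
F0 | step 9 | none | none
F3 | step 3 | (2R)-2,6,6-trimethyl-2-[(1E)-prop-1-en-1-yl]cyclohexan-1-one | C/C=C/[C@@]1(C)CCCC(C)(C)C1=O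
F4 | step 3 | (1R)-1,3,3-trimethyl-2-oxocyclohexane-1-carbaldehyde | O=C[C@@]1(C)CCCC(C)(C)C1=O
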